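**Plan**
- Retrosynthetic cuts: (a) the tiglate C–O bond; (b) the two bonds joining ring B to ring A, C1–C8a and C4–C4a, which give 3,6-bis(methoxymethoxy)benzyne and a 3-substituted furan; (c) the bond from furan C3 to the carbinol carbon C1′ (3-lithiofuran plus a Weinreb amide).
- Enabling feature: C1–C2–C3–C4 of ring B, oxygenated at C1 and C4 and carrying the side chain on C2, are the four carbons C2–C5 of a 3-substituted furan. Ring A is a symmetrical 3,6-dioxygenated benzene, so the aryne has no regiochemistry and either opening of the oxygen bridge leads to the same quinone.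
- Forward order: the side chain is joined to the furan (ketone, then carbinol); ring B is closed onto ring A by the cycloaddition; the bridge is opened and ring B oxidised to the quinone; the alcohol is freed and acylated; the ring A phenols are unmasked last.
- Stereochemistry: C1′ (S) is set by reagent-controlled reduction of the furyl ketone with (−)-Ipc2BCl and its C–O bond is never broken afterwards. The two bridgehead centres are transient. The E-alkene comes with tiglic acid.

Key step: step 6

Remark: the given SMILES is (S) at C1′, i.e. the tiglate of alkannin; the 5,8-dihydroxy-1,4-naphthoquinone core is a pair of fast tautomers, so only the oxidation level of the bicycle has to be delivered.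
Remark: the cycloaddition cannot distinguish the two furan faces, so cycloadduct 15 is expected as a pair of cis-bridgehead epimers. The number 15 stands for the pair; the (1R,4S) member is drawn, and the (1S,4R) member differs only in the two bridgehead descriptors. The bridge opening should likewise give two regioisomeric naphthols (16, 17). Each pair is taken on unseparated because both members lead to quinone 18.

**Route**

Step 1
Reactants: 1 2-bromohydroquinone (2-bromobenzene-1,4-diol)
Product: 2 2-bromo-1,4-bis(methoxymethoxy)benzene
Conditions: MOMCl, i-Pr2NEt, CH2Cl2, 0 °C → rt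
Reagents that add atoms: chloromethyl methyl ether (MOMCl), COCCl
Why: Williamson-type O-alkylation of both phenols under an amine base, which avoids the air-sensitive hydroquinone dianion and installs acetals that direct the later lithiation, survive organolithium, rhodium, cobalt/oxygen and fluoride, and leave under mild acid.

Step 2
Reactants: 3 4-methylpent-3-enoic acid
Product: 5 N-methoxy-N,4-dimethylpent-3-enamide, via 1-(imidazol-1-yl)-4-methylpent-3-en-1-one 4 (not isolated)
Conditions: 1,1′-carbonyldiimidazole (CDI), CH2Cl2, 0 °C → rt; then MeNH(OMe)·HCl, rt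
Reagents that add atoms: N,O-dimethylhydroxylamine hydrochloride, CNOC.Cl
Why: Weinreb amide formation through the acyl imidazolide, whose nearly neutral conditions should keep the β,γ-alkene out of conjugation.

Step 3
Reactants: 6 3-bromofuran; 5 N-methoxy-N,4-dimethylpent-3-enamide
Product: 9 1-(furan-3-yl)-4-methylpent-3-en-1-one, via 3-lithiofuran 7 (not isolated), via lithium hemiaminal alkoxide 8 (not isolated)
Conditions: 6, n-BuLi, THF, −78 °C; then 5, −78 °C; sat. aq NH4Cl
Reagents that add atoms: none
Why: Bromine–lithium exchange followed by Weinreb ketone synthesis, in which 3-lithiofuran keeps its position at −78 °C, adds once to give a chelated tetrahedral alkoxide that cannot over-add, and the cold, weakly acidic quench should release the ketone without moving the alkene into conjugation.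

Step 4
Reactants: 9 1-(furan-3-yl)-4-methylpent-3-en-1-one
Product: 11 (S)-1-(furan-3-yl)-4-methylpent-3-en-1-ol, via alkoxy(chloro)isopinocampheylborane 10 (not isolated)
Conditions: (−)-Ipc2BCl, THF, −25 °C; then HN(CH2CH2OH)2, Et2O, rt
Reagents that add atoms: none
Why: Asymmetric reduction with (−)-B-chlorodiisopinocampheylborane (DIP-Cl reduction), in which hydride passes from one isopinocampheyl group through a six-membered boat-like transition state with the flat 3-furyl ring in the aryl (large) position and the CH2 chain in the small one, the sense that gives (S)-carbinols from aryl alkyl ketones, in a base-free medium that should not isomerise the alkene.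

Step 5
Reactants: 11 (S)-1-(furan-3-yl)-4-methylpent-3-en-1-ol
Product: 12 (S)-3-[1-(tert-butyldimethylsilyloxy)-4-methylpent-3-en-1-yl]furan
Conditions: TBSCl, imidazole, DMF, rt
Reagents that add atoms: tert-butyldimethylsilyl chloride, CC(C)(C)[Si](C)(C)Cl
Why: Imidazole-promoted silylation of the secondary alcohol, which removes the acidic O–H and a nucleophilic alkoxide from the aryne step and can later be cleaved by fluoride without touching the acetals.

Step 6
Reactants: 2 2-bromo-1,4-bis(methoxymethoxy)benzene; 12 (S)-3-[1-(tert-butyldimethylsilyloxy)-4-methylpent-3-en-1-yl]furan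
Product: 15 (1R,4S)-2-[(S)-1-(tert-butyldimethylsilyloxy)-4-methylpent-3-en-1-yl]-5,8-bis(methoxymethoxy)-1,4-dihydro-1,4-epoxynaphthalene (expected together with its (1S,4R) bridgehead epimer; the pair carries this one number), via 2-bromo-3-lithio-1,4-bis(methoxymethoxy)benzene 13 (not isolated), via 3,6-bis(methoxymethoxy)benzyne 14 (not isolated)
Conditions: 2 (2.5 equiv), LiTMP (lithium 2,2,6,6-tetramethylpiperidide, from 2,2,6,6-tetramethylpiperidine and n-BuLi; 2.4 equiv), THF, −78 °C; then 12 (1 equiv), −78 °C → rt
Reagents that add atoms: none
Why: LiTMP removes the ring proton of 2 that lies between bromine and a methoxymethoxy group (inductive acidification plus lithium coordination), and on warming aryllithium 13 loses LiBr to give the symmetrical aryne 14, which the furan diene of 12 captures in a concerted, suprafacial [4+2] cycloaddition across furan C2 and C5. The closest known reaction type is the Diels–Alder trapping of 3,6-dialkoxybenzynes, generated from 2-halo-1,4-dialkoxybenzenes with lithium amides, by furans to give 1,4-epoxy-1,4-dihydronaphthalenes. Ring B closes as a six-membered carbocycle by intermolecular [4+2] cycloaddition in which both new σ-bonds (C1–C8a and C4–C4a) form in one step, the furan oxygen ending as a one-atom bridge over C1 and C4. The two new bridgehead stereocentres are necessarily cis because the diene adds suprafacially within a bicyclic frame, while the face of the furan that reacts relative to the remote C1′ centre is not controlled, so both bridgehead epimers of 15 should form, which is harmless because both bridgeheads become sp2 in step 7. The step needs only chemoselectivity: the symmetry of 14 removes regiochemistry, the amide base is consumed by the more acidic arene before 12 is added so the furan α-positions are not metalated, furan is a far better aryne trap than the trisubstituted alkene (ene reaction) or the hindered amine, and the silyl ether keeps C1′ inert.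

Step 7
Reactants: 15 2-[(S)-1-(tert-butyldimethylsilyloxy)-4-methylpent-3-en-1-yl]-5,8-bis(methoxymethoxy)-1,4-dihydro-1,4-epoxynaphthalene (pair of bridgehead epimers)
Product: 18 2-[(S)-1-(tert-butyldimethylsilyloxy)-4-methylpent-3-en-1-yl]-5,8-bis(methoxymethoxy)naphthalene-1,4-dione, via 2-substituted 1-naphthol 16 (not isolated), via 3-substituted 1-naphthol 17 (not isolated)
Conditions: [Rh(CO)2Cl]2 (cat.), ClCH2CH2Cl, 60 °C; then Co(salen) (N,N′-bis(salicylidene)ethylenediaminocobalt, C16H14CoN2O2, cat.), O2 (1 atm), MeCN, rt
Reagents that add atoms: dioxygen, O=O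
Why: Monovalent rhodium inserts into a strained allylic–benzylic bridgehead C–O bond and the opened species aromatises to the 1-naphthol (the known rhodium-catalysed isomerisation of 7-oxabenzonorbornadienes), after which divalent cobalt–salen with oxygen oxygenates the free para position (the known aerobic naphthol-to-1,4-naphthoquinone oxidation), so that 16 and 17 converge on one quinone because ring A is symmetrical, the air-sensitive naphthols are never handled, and C1′ is untouched.

Step 8
Reactants: 18 2-[(S)-1-(tert-butyldimethylsilyloxy)-4-methylpent-3-en-1-yl]-5,8-bis(methoxymethoxy)naphthalene-1,4-dione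
Product: 19 2-[(S)-1-hydroxy-4-methylpent-3-en-1-yl]-5,8-bis(methoxymethoxy)naphthalene-1,4-dione
Conditions: HF·pyridine, pyridine, THF, 0 °C → rt
Reagents that add atoms: none
Why: Fluoride-driven desilylation under buffered, non-basic conditions, which should spare the methoxymethyl acetals, the base-sensitive quinone and the alkene and does not break the C1′–O bond.

Step 9
Reactants: 19 2-[(S)-1-hydroxy-4-methylpent-3-en-1-yl]-5,8-bis(methoxymethoxy)naphthalene-1,4-dione; 20 tiglic acid ((E)-2-methylbut-2-enoic acid)
Product: 22 (S)-1-[5,8-bis(methoxymethoxy)-1,4-dioxo-1,4-dihydronaphthalen-2-yl]-4-methylpent-3-en-1-yl (E)-2-methylbut-2-enoate, via O-tigloyl-N,N′-dicyclohexylisourea 21 (not isolated)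
Conditions: N,N′-dicyclohexylcarbodiimide (DCC), 4-(dimethylamino)pyridine (DMAP, cat.), CH2Cl2, 0 °C → rt
Reagents that add atoms: none
Why: Steglich esterification, in which the carbodiimide-activated acid is passed by DMAP to the secondary alcohol so that the new bond forms at oxygen and C1′ keeps its (S) configuration, the E-tiglate being the thermodynamically preferred geometry and no phenol being free to compete.

Step 10
Reactants: 22 (S)-1-[5,8-bis(methoxymethoxy)-1,4-dioxo-1,4-dihydronaphthalen-2-yl]-4-methylpent-3-en-1-yl (E)-2-methylbut-2-enoate
Product: 23 (S)-1-(5,8-dihydroxy-1,4-dioxo-1,4-dihydronaphthalen-2-yl)-4-methylpent-3-en-1-yl (E)-2-methylbut-2-enoate (alkannin tiglate, CNP0373203.1)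
Conditions: 3 M aq HCl, THF, 0 °C → rt
Reagents that add atoms: none
Why: Acid-catalysed acetal hydrolysis of the two aryl methoxymethyl ethers, favoured because each leaving phenol is peri to a quinone carbonyl and ends in a strong hydrogen bond, on a substrate whose C1′ oxygen is already acylated, so the acid-induced cyclisation of a free C1′ hydroxyl onto the prenyl alkene cannot occur and dilute acid at or below room temperature should leave the ester, both alkenes and the stereocentre intact.

**Compound list**

1 | 2-bromohydroquinone | Oc1ccc(O)c(Br)c1 | starting material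
2 | 2-bromo-1,4-bis(methoxymethoxy)benzene | COCOc1ccc(OCOC)c(Br)c1 | intermediate
3 | 4-methylpent-3-enoic acid | CC(C)=CCC(=O)O | starting material
4 | 1-(imidazol-1-yl)-4-methylpent-3-en-1-one | CC(C)=CCC(=O)n1ccnc1 | intermediate (not isolated)
5 | N-methoxy-N,4-dimethylpent-3-enamide | CC(C)=CCC(=O)N(C)OC | intermediate
6 | 3-bromofuran | Brc1ccoc1 | starting material
7 | 3-lithiofuran | [Li]c1ccoc1 | intermediate (not isolated)
8 | lithium 1-(furan-3-yl)-1-[methoxy(methyl)amino]-4-methylpent-3-en-1-olate | [Li]OC(CC=C(C)C)(c1ccoc1)N(C)OC | intermediate (not isolated)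
9 | 1-(furan-3-yl)-4-methylpent-3-en-1-one | CC(C)=CCC(=O)c1ccoc1 | intermediate
10 | chloro[(S)-1-(furan-3-yl)-4-methylpent-3-en-1-yloxy](isopinocampheyl)borane | C[C@H]1[C@H](B(Cl)O[C@@H](CC=C(C)C)c3ccoc3)C[C@@H]2C[C@H]1C2(C)C | intermediate (not isolated)
11 | (S)-1-(furan-3-yl)-4-methylpent-3-en-1-ol | O[C@@H](CC=C(C)C)c1ccoc1 | intermediate
12 | (S)-3-[1-(tert-butyldimethylsilyloxy)-4-methylpent-3-en-1-yl]furan | CC(C)(C)[Si](C)(C)O[C@@H](CC=C(C)C)c1ccoc1 | intermediate
13 | 2-bromo-3-lithio-1,4-bis(methoxymethoxy)benzene | COCOc1ccc(OCOC)c(Br)c1[Li] | intermediate (not isolated)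
14 | 3,6-bis(methoxymethoxy)benzyne | COCOC1=CC=C(OCOC)C#C1 | intermediate (not isolated)
15 | (1R,4S)-2-[(S)-1-(tert-butyldimethylsilyloxy)-4-methylpent-3-en-1-yl]-5,8-bis(methoxymethoxy)-1,4-dihydro-1,4-epoxynaphthalene (drawn member of the pair of bridgehead epimers that is expected and carried on under this number) | COCOc1ccc(OCOC)c2c1[C@@H]1O[C@H]2C=C1[C@@H](O[Si](C)(C)C(C)(C)C)CC=C(C)C | intermediate
16 | 2-[(S)-1-(tert-butyldimethylsilyloxy)-4-methylpent-3-en-1-yl]-5,8-bis(methoxymethoxy)naphthalen-1-ol | COCOc1ccc(OCOC)c2c1ccc([C@@H](O[Si](C)(C)C(C)(C)C)CC=C(C)C)c2O | intermediate (not isolated)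
17 | 3-[(S)-1-(tert-butyldimethylsilyloxy)-4-methylpent-3-en-1-yl]-5,8-bis(methoxymethoxy)naphthalen-1-ol | COCOc1ccc(OCOC)c2c1cc([C@@H](O[Si](C)(C)C(C)(C)C)CC=C(C)C)cc2O | intermediate (not isolated)
18 | 2-[(S)-1-(tert-butyldimethylsilyloxy)-4-methylpent-3-en-1-yl]-5,8-bis(methoxymethoxy)naphthalene-1,4-dione | CC(C)(C)[Si](C)(C)O[C@@H](CC=C(C)C)C1=CC(=O)c2c(OCOC)ccc(OCOC)c2C1=O | intermediate
19 | 2-[(S)-1-hydroxy-4-methylpent-3-en-1-yl]-5,8-bis(methoxymethoxy)naphthalene-1,4-dione | O[C@@H](CC=C(C)C)C1=CC(=O)c2c(OCOC)ccc(OCOC)c2C1=O | intermediate
20 | tiglic acid ((E)-2-methylbut-2-enoic acid) | C/C=C(\C)C(=O)O | starting material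
21 | O-tigloyl-N,N′-dicyclohexylisourea | C/C=C(\C)C(=O)OC(=NC1CCCCC1)NC1CCCCC1 | intermediate (not isolated)
22 | (S)-1-[5,8-bis(methoxymethoxy)-1,4-dioxo-1,4-dihydronaphthalen-2-yl]-4-methylpent-3-en-1-yl (E)-2-methylbut-2-enoate | C/C=C(\C)C(=O)O[C@@H](CC=C(C)C)C1=CC(=O)c2c(OCOC)ccc(OCOC)c2C1=O | intermediate
23 | (S)-1-(5,8-dihydroxy-1,4-dioxo-1,4-dihydronaphthalen-2-yl)-4-methylpent-3-en-1-yl (E)-2-methylbut-2-enoate | C/C=C(\C)C(=O)O[C@@H](CC=C(C)C)C1=CC(=O)c2c(O)ccc(O)c2C1=O | target

**Count**

Total steps: 10. Longest linear sequence: 9 steps (3 → 5 → 9 → 11 → 12 → 15 → 18 → 19 → 22 → 23).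

**Steps most likely to fail**

Step 6. The aryne is released while its own aryllithium precursor and the liberated amine are still present, so self-arylation or amination may outrun the cycloaddition, and any surviving amide base may metalate the furan α-positions; the valuable furan would then be recovered or lost. The fallback releases the same aryne by halogen–lithium exchange of an ortho-bromoaryl triflate, where no amide is present and the aryllithium eliminates as fast as it forms. It sets out from 2: deprotonation with LiN(i-Pr)2 in THF at −78 °C gives 13, which is quenched with B(OMe)3 to dimethyl [2-bromo-3,6-bis(methoxymethoxy)phenyl]boronate F1. Oxidation with H2O2 and aqueous NaOH should give 2-bromo-3,6-bis(methoxymethoxy)phenol F2, and Tf2O with pyridine in CH2Cl2 should give 2-bromo-3,6-bis(methoxymethoxy)phenyl trifluoromethanesulfonate F3. Slow addition of n-BuLi to F3 and 12 in toluene at −78 °C is expected to form 2-lithio-3,6-bis(methoxymethoxy)phenyl trifluoromethanesulfonate F4, which loses LiOTf at once to give 14 in the presence of the furan. The route is rejoined at 15.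

Step 7. The oxygenation stage may stall or go astray: cobalt-bound superoxide has to reach C4 of naphthol 17, which lies between the side chain and a peri acetal, so ortho-oxygenation or oxidative coupling of the electron-rich naphthols may take over, and rhodium residues may interfere in the one-flask protocol. The fallback separates the two events and replaces aerobic catalysis by a stoichiometric oxidant. It sets out from 15: the rhodium isomerisation is run alone, the naphthol pair 16/17 is isolated quickly under argon, and the pair is oxidised with potassium nitrosodisulfonate, ON(SO3K)2, in KH2PO4-buffered acetone–water (Teuber oxidation), a small oxidant known to take hindered 1-naphthols to 1,4-quinones at neutral pH. The route is rejoined at 18; this detour makes no compound outside the list (F0).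

Step 10. Once the naphthazarin is unveiled, the acid may ionise the C1′–O bond (loss of the tiglate or erosion of configuration) or hydrate the prenyl alkene. The fallback changes the order so that the ester never sees acid and the last step is a neutral acylation. It sets out from 18: 3 M aq HCl in THF removes the acetals while the C1′ oxygen is still silylated, giving 2-[(S)-1-(tert-butyldimethylsilyloxy)-4-methylpent-3-en-1-yl]-5,8-dihydroxynaphthalene-1,4-dione F5. HF·pyridine then gives alkannin, 5,8-dihydroxy-2-[(S)-1-hydroxy-4-methylpent-3-en-1-yl]naphthalene-1,4-dione F6 (any silyl loss in the acid step leads to the same compound). Steglich esterification of F6 with 20 (DCC, cat. DMAP, via 21) should acylate only the aliphatic hydroxyl, because the two phenols are locked in hydrogen bonds to the quinone carbonyls. The route is rejoined at 23.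

**Further compounds**

F1 | step 6 | dimethyl [2-bromo-3,6-bis(methoxymethoxy)phenyl]boronate | COCOc1ccc(OCOC)c(B(OC)OC)c1Br
F2 | step 6 | 2-bromo-3,6-bis(methoxymethoxy)phenol | COCOc1ccc(OCOC)c(O)c1Br
F3 | step 6 | 2-bromo-3,6-bis(methoxymethoxy)phenyl trifluoromethanesulfonate | COCOc1ccc(OCOC)c(OS(=O)(=O)C(F)(F)F)c1Br
F4 | step 6 | 2-lithio-3,6-bis(methoxymethoxy)phenyl trifluoromethanesulfonate | COCOc1ccc(OCOC)c(OS(=O)(=O)C(F)(F)F)c1[Li]
F0 | step 7 | none | none
F5 | step 10 | 2-[(S)-1-(tert-butyldimethylsilyloxy)-4-methylpent-3-en-1-yl]-5,8-dihydroxynaphthalene-1,4-dione | CC(C)(C)[Si](C)(C)O[C@@H](CC=C(C)C)C1=CC(=O)c2c(O)ccc(O)c2C1=O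
F6 | step 10 | alkannin, 5,8-dihydroxy-2-[(S)-1-hydroxy-4-methylpent-3-en-1-yl]naphthalene-1,4-dione | O[C@@H](CC=C(C)C)C1=CC(=O)c2c(O)ccc(O)c2C1=O
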